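**Plan**

- Core numbering (3,7-dioxabicyclo[3.3.0]octan-8-one): C1 and C5 ring fusion, C2 (catechol ring), O3, C4H2, C6 (guaiacyl ring), O7, C8=O. Retrosynthetic cuts: the three aryl O–Si bonds; then C5–C6 together with one C4–H bond, which opens the lactone ring to a protected vanillin and a (2S,3S)-2-aryl-2,3-dihydrofuran-3-carboxylic acid; then the enol ether C=C (from a lactol); then the C1–C2 aldol bond.
- Forward order: syn-aldol (C1–C2), alkene cleavage and lactol closure (tetrahydrofuran ring), dehydration to the 2,3-dihydrofuran, auxiliary removal, O-acylation of the aldehyde and cation–enol ether closure of the lactone ring (C5–C6) with hydride finish at C4, desilylation.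
- Enabling feature: C6 is an aldehyde-level carbon flanked by the lactone oxygen O7 and a para-oxygenated benzene ring, so it can be a stabilised acyloxy-benzylic cation held to C1 through O7–C8(=O). C5 is the β-carbon of the enol ether O3–C4=C5 of the dihydrofuran ring, so it is the nucleophile, and the oxocarbenium ion left at C4 has the right oxidation level to become the OCH2 group with a silane.
- Stereochemistry: C1 and C2 from the (S)-4-benzyloxazolidinone boron aldol (syn, which becomes trans on the ring); C5 from the cis ring fusion imposed by the ester tether; C6 from placement of the aryl group on the convex face.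

Key step: step 8

**Route**

Step 1
Reactants: 1 3,4-dihydroxybenzaldehyde
Product: 2 3,4-bis(triisopropylsilyloxy)benzaldehyde
Conditions: i-Pr3SiCl (2.4 equiv), imidazole (5 equiv), DMF, 23 °C
Reagents that add atoms: chlorotriisopropylsilane, CC(C)[Si](Cl)(C(C)C)C(C)C
Why: Imidazole-promoted silylation of both phenols (silyl ether protection) should give aryl ethers that tolerate the later boron aldol, periodate, amine base, hydroperoxide and ZnCl2 and fall to fluoride at the end.

Step 2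
Reactants: 3 (S)-4-benzyloxazolidin-2-one; 4 pent-4-enoyl chloride
Product: 6 (S)-4-benzyl-3-(pent-4-enoyl)oxazolidin-2-one, via lithium oxazolidinide 5 (not isolated)
Conditions: n-BuLi, THF, −78 °C; then 4, −78 → 0 °C
Reagents that add atoms: none
Why: N-Acylation of the lithiated oxazolidinone by the acid chloride is the standard loading of this auxiliary and touches no stereocenter.

Step 3
Reactants: 6 (S)-4-benzyl-3-(pent-4-enoyl)oxazolidin-2-one; 2 3,4-bis(triisopropylsilyloxy)benzaldehyde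
Product: 9 (4S)-4-benzyl-3-[(2S)-2-{(S)-[3,4-bis(triisopropylsilyloxy)phenyl](hydroxy)methyl}pent-4-enoyl]oxazolidin-2-one, via boron enolate 7 (not isolated), via boron aldolate 8 (not isolated)
Conditions: n-Bu2BOTf, i-Pr2NEt, CH2Cl2, −78 → 0 °C; 2, −78 → 0 °C; then pH 7 buffer, MeOH, 30% H2O2, 0 °C
Reagents that add atoms: none
Why: Evans syn-aldol: the Z-boron enolate should react through a closed chair (Zimmerman–Traxler) transition state on the enolate face away from the benzyl group, which sets the future C1 (S) and C2 (S) in the syn relation that becomes trans on the ring.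

Step 4
Reactants: 9 (4S)-4-benzyl-3-[(2S)-2-{(S)-[3,4-bis(triisopropylsilyloxy)phenyl](hydroxy)methyl}pent-4-enoyl]oxazolidin-2-one
Product: 12 (4S)-4-benzyl-3-{(2S,3S)-2-[3,4-bis(triisopropylsilyloxy)phenyl]-5-hydroxytetrahydrofuran-3-carbonyl}oxazolidin-2-one (both anomers), via diol 10 (not isolated), via aldehyde 11 (not isolated)
Conditions: OsO4 (2 mol %), NaIO4 (4 equiv), 2,6-lutidine (2 equiv), 1,4-dioxane/H2O 3:1, 23 °C
Reagents that add atoms: sodium periodate, [Na+].[O-]I(=O)(=O)=O (terminal source of the lactol hydroxyl oxygen, passed on by osmium tetroxide, O=[Os](=O)(=O)=O)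
Why: Lemieux–Johnson cleavage of the terminal alkene should give the aldehyde, which the benzylic hydroxyl captures as the five-membered lactol; the anomeric center is not controlled and is removed in step 5.

Step 5
Reactants: 12 (4S)-4-benzyl-3-{(2S,3S)-2-[3,4-bis(triisopropylsilyloxy)phenyl]-5-hydroxytetrahydrofuran-3-carbonyl}oxazolidin-2-one
Product: 14 (4S)-4-benzyl-3-{(2S,3S)-2-[3,4-bis(triisopropylsilyloxy)phenyl]-2,3-dihydrofuran-3-carbonyl}oxazolidin-2-one, via anomeric mesylate 13 (not isolated)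
Conditions: MsCl (1.5 equiv), Et3N (5 equiv), CH2Cl2, −40 → 40 °C
Reagents that add atoms: none
Why: Sulfonylation of the lactol hydroxyl followed by amine-induced elimination through the ring oxocarbenium ion (the lactol-to-glycal type of dehydration) should give the cyclic enol ether; only the ring CH2 can lose a proton, and the two stereocenters are not touched.

Step 6
Reactants: 14 (4S)-4-benzyl-3-{(2S,3S)-2-[3,4-bis(triisopropylsilyloxy)phenyl]-2,3-dihydrofuran-3-carbonyl}oxazolidin-2-one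
Product: 16 (2S,3S)-2-[3,4-bis(triisopropylsilyloxy)phenyl]-2,3-dihydrofuran-3-carboxylic acid, via lithium percarboxylate 15 (not isolated)
Conditions: LiOH (2 equiv), 30% H2O2 (4 equiv), THF/H2O 3:1, 0 °C; Na2SO3 (aq), 0 °C; then cold 1 M HCl to pH 4, EtOAc, 0 °C; acid used at once
Reagents that add atoms: hydrogen peroxide, OO (as lithium hydroperoxide, [Li+].[O-]O; gives the carboxyl OH oxygen)
Why: Hydroperoxide cleavage of the auxiliary should attack the exocyclic imide carbonyl selectively without enolisation, and reduction of the percarboxylate by sulfite before acidification keeps any peracid away from the enol ether.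

Step 7
Reactants: 17 vanillin (4-hydroxy-3-methoxybenzaldehyde)
Product: 18 3-methoxy-4-(triisopropylsilyloxy)benzaldehyde
Conditions: i-Pr3SiCl (1.2 equiv), imidazole (2.5 equiv), DMF, 23 °C
Reagents that add atoms: chlorotriisopropylsilane, CC(C)[Si](Cl)(C(C)C)C(C)C
Why: Silyl ether protection keeps the phenol from being acylated in step 8 and leaves a para-oxygen donor for the benzylic cation.

Step 8
Reactants: 16 (2S,3S)-2-[3,4-bis(triisopropylsilyloxy)phenyl]-2,3-dihydrofuran-3-carboxylic acid; 18 3-methoxy-4-(triisopropylsilyloxy)benzaldehyde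
Product: 23 (1S,2S,5R,6S)-2-[3,4-bis(triisopropylsilyloxy)phenyl]-6-[3-methoxy-4-(triisopropylsilyloxy)phenyl]-3,7-dioxabicyclo[3.3.0]octan-8-one, via acid chloride 19 (not isolated), via chloro ester 20 (not isolated), via benzylic cation 21 (not isolated), via oxocarbenium ion 22 (not isolated)
Conditions: Me2C=C(Cl)NMe2 (1.05 equiv), CH2Cl2, 0 °C; then 18 (1.5 equiv), Et3SiH (3 equiv), 2,6-di-tert-butyl-4-methylpyridine (0.2 equiv), ZnCl2 (0.5 equiv), CH2Cl2 (0.02 M), −40 → 0 °C
Reagents that add atoms: none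
Why: Proposed new method: ZnCl2 should let acid chloride 19 acylate the carbonyl oxygen of 18 (the classical route to 1-chloroalkyl esters) and then ionise chloro ester 20 to the benzylic cation 21, which is stabilised by the para-silyloxy ring and the acyloxy oxygen and is already tied to the dihydrofuran through O–C(=O); C4 of the enol ether (the future C5) attacks this cation, which closes the γ-lactone by the new C–C bond and passes the charge to the ring oxygen as oxocarbenium ion 22, and Et3SiH reduces that ion to the OCH2 group with loss of Et3SiCl. The closest known reaction types are the Prins lactonisation of alkenoic acids with aldehydes through acyloxycarbenium ions and the Lewis-acid cyclisation of 3-(hydroxymethyl)-2,3-dihydrofurans with aryl acetals to furofurans, joined here to silane reduction of a cyclic oxocarbenium ion; new are the ester-linked cation, the five-membered closure and the reductive end. The lactone ring closes in a 5-exo-trig mode with respect to the enol ether C=C, with the cationic carbon and its oxygen inside the new ring. C5 is fixed by the tether, because the three-atom link that starts at C1 can reach the neighbouring carbon only on its own face, so the fusion is cis; C6 is set by approach of the E-configured cation with its aryl group turned away from the dihydrofuran ring, which places the aryl group on the convex face, and reversible ionisation of the benzylic C–O bond under the Lewis acid should drain any endo epimer to this more stable exo isomer. The step needs O-acylation of the aldehyde in preference to C-acylation of the enol ether, and ring closure before hydride reaches cation 21; the basic carbonyl oxygen of the electron-rich aldehyde used in excess, high dilution, and the advantage of intramolecular five-membered trapping over the weak hydride donor Et3SiH should secure both.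

Step 9
Reactants: 23 (1S,2S,5R,6S)-2-[3,4-bis(triisopropylsilyloxy)phenyl]-6-[3-methoxy-4-(triisopropylsilyloxy)phenyl]-3,7-dioxabicyclo[3.3.0]octan-8-one
Product: 24 (1S,2S,5R,6S)-2-(3,4-dihydroxyphenyl)-6-(4-hydroxy-3-methoxyphenyl)-3,7-dioxabicyclo[3.3.0]octan-8-one (CNP0268159.1)
Conditions: Bu4NF (3.3 equiv), AcOH (3.5 equiv), THF, 0 °C, argon
Reagents that add atoms: none
Why: Fluoride cleaves the three aryl Si–O bonds (desilylation), and the acetic acid buffer protonates the phenoxides so that the lactone and the air-sensitive catechol should survive; no stereocenter is involved.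

**Compound list**

1 | 3,4-dihydroxybenzaldehyde | O=Cc1ccc(O)c(O)c1 | starting material
2 | 3,4-bis(triisopropylsilyloxy)benzaldehyde | O=Cc1ccc(O[Si](C(C)C)(C(C)C)C(C)C)c(O[Si](C(C)C)(C(C)C)C(C)C)c1 | intermediate
3 | (S)-4-benzyloxazolidin-2-one | O=C1N[C@@H](Cc2ccccc2)CO1 | starting material
4 | pent-4-enoyl chloride | C=CCCC(=O)Cl | starting material
5 | lithium salt of (S)-4-benzyloxazolidin-2-one (not isolated) | [Li+].O=C1[N-][C@@H](Cc2ccccc2)CO1 | intermediate
6 | (S)-4-benzyl-3-(pent-4-enoyl)oxazolidin-2-one | C=CCCC(=O)N1[C@@H](Cc2ccccc2)COC1=O | intermediate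
7 | (Z)-dibutylboron enolate of 6 (not isolated) | C=CC/C=C(\OB(CCCC)CCCC)N1[C@@H](Cc2ccccc2)COC1=O | intermediate
8 | dibutylboron aldolate of 9 (not isolated) | O=C(N1[C@@H](Cc2ccccc2)COC1=O)[C@H]([C@H](OB(CCCC)CCCC)c1ccc(O[Si](C(C)C)(C(C)C)C(C)C)c(O[Si](C(C)C)(C(C)C)C(C)C)c1)CC=C | intermediate
9 | (4S)-4-benzyl-3-[(2S)-2-{(S)-[3,4-bis(triisopropylsilyloxy)phenyl](hydroxy)methyl}pent-4-enoyl]oxazolidin-2-one | O=C(N1[C@@H](Cc2ccccc2)COC1=O)[C@H]([C@H](O)c1ccc(O[Si](C(C)C)(C(C)C)C(C)C)c(O[Si](C(C)C)(C(C)C)C(C)C)c1)CC=C | intermediate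
10 | 4,5-dihydroxypentanoyl analogue of 9, both epimers at the new carbinol (not isolated) | O=C(N1[C@@H](Cc2ccccc2)COC1=O)[C@H]([C@H](O)c1ccc(O[Si](C(C)C)(C(C)C)C(C)C)c(O[Si](C(C)C)(C(C)C)C(C)C)c1)CC(O)CO | intermediate
11 | (4S)-4-benzyl-3-[(2S)-2-{(S)-[3,4-bis(triisopropylsilyloxy)phenyl](hydroxy)methyl}-4-oxobutanoyl]oxazolidin-2-one (not isolated) | O=C(N1[C@@H](Cc2ccccc2)COC1=O)[C@H]([C@H](O)c1ccc(O[Si](C(C)C)(C(C)C)C(C)C)c(O[Si](C(C)C)(C(C)C)C(C)C)c1)CC=O | intermediate
12 | (4S)-4-benzyl-3-{(2S,3S)-2-[3,4-bis(triisopropylsilyloxy)phenyl]-5-hydroxytetrahydrofuran-3-carbonyl}oxazolidin-2-one, both anomers | O=C(N1[C@@H](Cc2ccccc2)COC1=O)[C@H]1CC(O)O[C@@H]1c1ccc(O[Si](C(C)C)(C(C)C)C(C)C)c(O[Si](C(C)C)(C(C)C)C(C)C)c1 | intermediate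
13 | anomeric methanesulfonate of 12 (not isolated) | O=C(N1[C@@H](Cc2ccccc2)COC1=O)[C@H]1CC(OS(C)(=O)=O)O[C@@H]1c1ccc(O[Si](C(C)C)(C(C)C)C(C)C)c(O[Si](C(C)C)(C(C)C)C(C)C)c1 | intermediate
14 | (4S)-4-benzyl-3-{(2S,3S)-2-[3,4-bis(triisopropylsilyloxy)phenyl]-2,3-dihydrofuran-3-carbonyl}oxazolidin-2-one | O=C(N1[C@@H](Cc2ccccc2)COC1=O)[C@H]1C=CO[C@@H]1c1ccc(O[Si](C(C)C)(C(C)C)C(C)C)c(O[Si](C(C)C)(C(C)C)C(C)C)c1 | intermediate
15 | lithium (2S,3S)-2-[3,4-bis(triisopropylsilyloxy)phenyl]-2,3-dihydrofuran-3-carboperoxoate (not isolated) | [Li+].[O-]OC(=O)[C@H]1C=CO[C@@H]1c1ccc(O[Si](C(C)C)(C(C)C)C(C)C)c(O[Si](C(C)C)(C(C)C)C(C)C)c1 | intermediate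
16 | (2S,3S)-2-[3,4-bis(triisopropylsilyloxy)phenyl]-2,3-dihydrofuran-3-carboxylic acid | OC(=O)[C@H]1C=CO[C@@H]1c1ccc(O[Si](C(C)C)(C(C)C)C(C)C)c(O[Si](C(C)C)(C(C)C)C(C)C)c1 | intermediate
17 | vanillin (4-hydroxy-3-methoxybenzaldehyde) | COc1cc(C=O)ccc1O | starting material
18 | 3-methoxy-4-(triisopropylsilyloxy)benzaldehyde | COc1cc(C=O)ccc1O[Si](C(C)C)(C(C)C)C(C)C | intermediate
19 | (2S,3S)-2-[3,4-bis(triisopropylsilyloxy)phenyl]-2,3-dihydrofuran-3-carbonyl chloride (not isolated) | ClC(=O)[C@H]1C=CO[C@@H]1c1ccc(O[Si](C(C)C)(C(C)C)C(C)C)c(O[Si](C(C)C)(C(C)C)C(C)C)c1 | intermediate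
20 | chloro[3-methoxy-4-(triisopropylsilyloxy)phenyl]methyl (2S,3S)-2-[3,4-bis(triisopropylsilyloxy)phenyl]-2,3-dihydrofuran-3-carboxylate, both epimers at the chlorine-bearing carbon (not isolated) | COc1cc(C(Cl)OC(=O)[C@H]2C=CO[C@@H]2c2ccc(O[Si](C(C)C)(C(C)C)C(C)C)c(O[Si](C(C)C)(C(C)C)C(C)C)c2)ccc1O[Si](C(C)C)(C(C)C)C(C)C | intermediate
21 | acyloxy-stabilised benzylic cation formed from 20 by loss of chloride (not isolated) | COc1cc([CH+]OC(=O)[C@H]2C=CO[C@@H]2c2ccc(O[Si](C(C)C)(C(C)C)C(C)C)c(O[Si](C(C)C)(C(C)C)C(C)C)c2)ccc1O[Si](C(C)C)(C(C)C)C(C)C | intermediate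
22 | ring oxocarbenium ion of 23 (C4=O3 cation, configuration as in 23; not isolated) | COc1cc([C@H]2OC(=O)[C@H]3[C@@H]2C=[O+][C@@H]3c2ccc(O[Si](C(C)C)(C(C)C)C(C)C)c(O[Si](C(C)C)(C(C)C)C(C)C)c2)ccc1O[Si](C(C)C)(C(C)C)C(C)C | intermediate
23 | (1S,2S,5R,6S)-2-[3,4-bis(triisopropylsilyloxy)phenyl]-6-[3-methoxy-4-(triisopropylsilyloxy)phenyl]-3,7-dioxabicyclo[3.3.0]octan-8-one | COc1cc([C@H]2OC(=O)[C@H]3[C@@H]2CO[C@@H]3c2ccc(O[Si](C(C)C)(C(C)C)C(C)C)c(O[Si](C(C)C)(C(C)C)C(C)C)c2)ccc1O[Si](C(C)C)(C(C)C)C(C)C | intermediate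
24 | (1S,2S,5R,6S)-2-(3,4-dihydroxyphenyl)-6-(4-hydroxy-3-methoxyphenyl)-3,7-dioxabicyclo[3.3.0]octan-8-one (CNP0268159.1) | COc1cc([C@H]2OC(=O)[C@H]3[C@@H]2CO[C@@H]3c2ccc(O)c(O)c2)ccc1O | target

**Step count and risks**

Total step count: 9. Longest linear sequence: 7 steps (steps 2, 3, 4, 5, 6, 8, 9; the sequence through step 1 is equally long).

Steps most likely to fail:

1. Step 8 (proposed new method). What may go wrong: C-acylation or oligomerisation of the enol ether by the activated acid chloride instead of O-acylation of the aldehyde, hydride capture of the benzylic cation before ring closure, or poor facial selectivity at C6. The fallback uses known chemistry, exchanges the roles of the two aldehydes and closes the tetrahydrofuran ring last (C1–C2 bond); it sets out from 6 and 18 and comes back at 23.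
   - Syn-aldol of 6 with 18 (n-Bu2BOTf, i-Pr2NEt, CH2Cl2, −78 → 0 °C) would give (4S)-4-benzyl-3-[(2S)-2-{(S)-hydroxy[3-methoxy-4-(triisopropylsilyloxy)phenyl]methyl}pent-4-enoyl]oxazolidin-2-one F1.
   - OsO4/NaIO4 cleavage would give the lactol (4S)-4-benzyl-3-{(2S,3S)-5-hydroxy-2-[3-methoxy-4-(triisopropylsilyloxy)phenyl]tetrahydrofuran-3-carbonyl}oxazolidin-2-one F2.
   - MsCl/Et3N would give (4S)-4-benzyl-3-{(2S,3S)-2-[3-methoxy-4-(triisopropylsilyloxy)phenyl]-2,3-dihydrofuran-3-carbonyl}oxazolidin-2-one F3.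
   - LiBH4 (THF, MeOH, 0 °C) would release the auxiliary and give {(2S,3R)-2-[3-methoxy-4-(triisopropylsilyloxy)phenyl]-2,3-dihydrofuran-3-yl}methanol F4.
   - Aldehyde 2 would be converted with HC(OMe)3 and pyridinium p-toluenesulfonate in MeOH into 3,4-bis(triisopropylsilyloxy)benzaldehyde dimethyl acetal F5.
   - Me3SiOTf (CH2Cl2, −78 → −20 °C) would join F4 and F5 by acetal exchange and alkoxycarbenium cyclisation onto the enol ether, the established dihydrofuran entry to furofurans. Methanol traps C8, giving (1S,2S,5R,6S)-2-[3,4-bis(triisopropylsilyloxy)phenyl]-8-methoxy-6-[3-methoxy-4-(triisopropylsilyloxy)phenyl]-3,7-dioxabicyclo[3.3.0]octane F6; prolonged contact with the same Lewis acid would equilibrate the new benzylic center to the exo-aryl isomer.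
   - CrO3/H2SO4 in acetone at 0 °C would oxidise the cyclic methyl acetal directly to lactone 23.

2. Step 5. What may go wrong: sluggish elimination of the anomeric sulfonate or chloride, or base-induced ring opening by β-elimination next to the imide and epimerisation. The fallback builds the enol ether by ring-closing metathesis instead of elimination; it sets out from 3 and 2 and comes back at 14.
   - Acylation of 3 with (E)-but-2-enoyl chloride (n-BuLi, THF, −78 °C) would give (S)-4-benzyl-3-[(E)-but-2-enoyl]oxazolidin-2-one F7.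
   - Its boron dienolate (n-Bu2BOTf, Et3N, CH2Cl2) should add to 2 at the α-carbon (deconjugative syn-aldol) to give (4S)-4-benzyl-3-[(2S)-2-{(S)-[3,4-bis(triisopropylsilyloxy)phenyl](hydroxy)methyl}but-3-enoyl]oxazolidin-2-one F8.
   - Vinyl transfer from butyl vinyl ether (Pd(OCOCF3)2, 4,7-diphenyl-1,10-phenanthroline, Et3N, 75 °C) would give (4S)-4-benzyl-3-[(2S)-2-{(S)-[3,4-bis(triisopropylsilyloxy)phenyl](ethenyloxy)methyl}but-3-enoyl]oxazolidin-2-one F9.
   - Ring-closing metathesis with the second-generation Grubbs catalyst (toluene, 70 °C) would close the enol ether C=C and return 14.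

3. Step 6. What may go wrong: β-elimination or double-bond migration under the basic conditions, loss of aryl silyl groups, oxidation of the enol ether at the peracid stage, or hydration of the enol ether on acidification. The fallback removes the auxiliary before the enol ether exists and frees the acid under neutral conditions; it sets out from 9 and comes back at 16.
   - Methanolysis of 9 (MeMgBr, MeOH, 0 °C) would give methyl (2S)-2-{(S)-[3,4-bis(triisopropylsilyloxy)phenyl](hydroxy)methyl}pent-4-enoate F10.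
   - OsO4/NaIO4 would give methyl (2S,3S)-2-[3,4-bis(triisopropylsilyloxy)phenyl]-5-hydroxytetrahydrofuran-3-carboxylate F11.
   - MsCl/Et3N would give methyl (2S,3S)-2-[3,4-bis(triisopropylsilyloxy)phenyl]-2,3-dihydrofuran-3-carboxylate F12.
   - Me3SnOH (ClCH2CH2Cl, 70 °C; cold dilute KHSO4 wash) would cleave the methyl ester and return 16.

Further compounds
F1 | step 8 | (4S)-4-benzyl-3-[(2S)-2-{(S)-hydroxy[3-methoxy-4-(triisopropylsilyloxy)phenyl]methyl}pent-4-enoyl]oxazolidin-2-one | COc1cc([C@@H](O)[C@H](CC=C)C(=O)N2[C@@H](Cc3ccccc3)COC2=O)ccc1O[Si](C(C)C)(C(C)C)C(C)C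
F2 | step 8 | (4S)-4-benzyl-3-{(2S,3S)-5-hydroxy-2-[3-methoxy-4-(triisopropylsilyloxy)phenyl]tetrahydrofuran-3-carbonyl}oxazolidin-2-one | COc1cc([C@H]2OC(O)C[C@@H]2C(=O)N2[C@@H](Cc3ccccc3)COC2=O)ccc1O[Si](C(C)C)(C(C)C)C(C)C
F3 | step 8 | (4S)-4-benzyl-3-{(2S,3S)-2-[3-methoxy-4-(triisopropylsilyloxy)phenyl]-2,3-dihydrofuran-3-carbonyl}oxazolidin-2-one | COc1cc([C@H]2OC=C[C@@H]2C(=O)N2[C@@H](Cc3ccccc3)COC2=O)ccc1O[Si](C(C)C)(C(C)C)C(C)C
F4 | step 8 | {(2S,3R)-2-[3-methoxy-4-(triisopropylsilyloxy)phenyl]-2,3-dihydrofuran-3-yl}methanol | COc1cc([C@H]2OC=C[C@@H]2CO)ccc1O[Si](C(C)C)(C(C)C)C(C)C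
F5 | step 8 | 3,4-bis(triisopropylsilyloxy)benzaldehyde dimethyl acetal | COC(OC)c1ccc(O[Si](C(C)C)(C(C)C)C(C)C)c(O[Si](C(C)C)(C(C)C)C(C)C)c1
F6 | step 8 | (1S,2S,5R,6S)-2-[3,4-bis(triisopropylsilyloxy)phenyl]-8-methoxy-6-[3-methoxy-4-(triisopropylsilyloxy)phenyl]-3,7-dioxabicyclo[3.3.0]octane, both C8 epimers | COc1cc([C@H]2OC(OC)[C@H]3[C@@H]2CO[C@@H]3c2ccc(O[Si](C(C)C)(C(C)C)C(C)C)c(O[Si](C(C)C)(C(C)C)C(C)C)c2)ccc1O[Si](C(C)C)(C(C)C)C(C)C
F7 | step 5 | (S)-4-benzyl-3-[(E)-but-2-enoyl]oxazolidin-2-one | C/C=C/C(=O)N1[C@@H](Cc2ccccc2)COC1=O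
F8 | step 5 | (4S)-4-benzyl-3-[(2S)-2-{(S)-[3,4-bis(triisopropylsilyloxy)phenyl](hydroxy)methyl}but-3-enoyl]oxazolidin-2-one | O=C(N1[C@@H](Cc2ccccc2)COC1=O)[C@H]([C@H](O)c1ccc(O[Si](C(C)C)(C(C)C)C(C)C)c(O[Si](C(C)C)(C(C)C)C(C)C)c1)C=C
F9 | step 5 | (4S)-4-benzyl-3-[(2S)-2-{(S)-[3,4-bis(triisopropylsilyloxy)phenyl](ethenyloxy)methyl}but-3-enoyl]oxazolidin-2-one | O=C(N1[C@@H](Cc2ccccc2)COC1=O)[C@H]([C@H](OC=C)c1ccc(O[Si](C(C)C)(C(C)C)C(C)C)c(O[Si](C(C)C)(C(C)C)C(C)C)c1)C=C
F10 | step 6 | methyl (2S)-2-{(S)-[3,4-bis(triisopropylsilyloxy)phenyl](hydroxy)methyl}pent-4-enoate | COC(=O)[C@H]([C@H](O)c1ccc(O[Si](C(C)C)(C(C)C)C(C)C)c(O[Si](C(C)C)(C(C)C)C(C)C)c1)CC=C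
F11 | step 6 | methyl (2S,3S)-2-[3,4-bis(triisopropylsilyloxy)phenyl]-5-hydroxytetrahydrofuran-3-carboxylate, both anomers | COC(=O)[C@H]1CC(O)O[C@@H]1c1ccc(O[Si](C(C)C)(C(C)C)C(C)C)c(O[Si](C(C)C)(C(C)C)C(C)C)c1
F12 | step 6 | methyl (2S,3S)-2-[3,4-bis(triisopropylsilyloxy)phenyl]-2,3-dihydrofuran-3-carboxylate | COC(=O)[C@H]1C=CO[C@@H]1c1ccc(O[Si](C(C)C)(C(C)C)C(C)C)c(O[Si](C(C)C)(C(C)C)C(C)C)c1
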